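## Retrosynthetic overview

1. All nine benzene rings (A–I) are bought as arenes and no ring is built. The work is five diaryl ether bonds and three biaryl bonds, followed by a 22-fold O-demethylation of the permethyl ether 25.
2. C4–O–D1 is cut last (Ullmann ether synthesis), giving D1 phenol 13 (rings D, E, F, H, I) and aryl bromide 24 (rings A, B, G, C).
3. Feature that carries the plan: bonds E5–H1 and F5–I1 each start at a carbon ortho to a phenolic oxygen (E4–O, F4–O), on a ring whose para carbon (E1, F1) is blocked by the ether oxygen to ring D. Each ends at a C–H of a threefold-symmetric phloroglucinol ring, and both are tetra-ortho-substituted. They are cut together as a two-directional C–H/C–H coupling of bis-phenol 7 with 1,3,5-trimethoxybenzene 8.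
4. 7 comes from a double SNAr of phenol 3 on 2,6-difluoro-4-methoxybenzaldehyde 4. The D1 formyl group activates D2–F and D6–F, keeps ring D out of the oxidation, and is later exchanged for D1–OH by Baeyer–Villiger oxidation.
5. 24 comes from the same phenol 3 (A1–O–B1 Ullmann), the same dehydrogenative arylation (B5–G1), and an SNAr of B4–OH on fluoroaldehyde 20, whose formyl group becomes C2–OMe. Order of joining: D+E+F, then H and I; A+B, then G, then C; then the two halves.

Key step: step 5

Ring labels:
- A is the terminal 3,5-dihydroxyphenoxy ring.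
- B carries B1–O–A, B2/B6–OH, B3–H, B4–O–C and B5–G1.
- G is the trihydroxyphenyl ring on B5.
- C carries C1–O–B4, C2/C6–OH and C4–O–D1.
- D carries D1–O–C4, D2–O–E1, D6–O–F1 and D4–OH.
- E and F carry position 1 as the ether to D, 2/4/6 as OH, 3 as H and 5 as aryl.
- H and I are the trihydroxyphenyl rings on E5 and F5.

Remark on the chemistry: the target has no stereocentre. The three biaryl axes are not stereogenic, because rings G, H and I each carry two identical ortho substituents, so no stereocontrol is needed.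

## Route

Step 1
Reactants: 1 2,6-dimethoxy-1,4-benzoquinone
Product: 2 2,6-dimethoxybenzene-1,4-diol
Conditions: Na2S2O4, EtOAc/H2O, rt, N2
Reagents that add atoms: none
Why: Two-electron quinone-to-hydroquinone reduction by dithionite is fast and leaves both methoxy groups untouched.

Step 2
Reactants: 2 2,6-dimethoxybenzene-1,4-diol
Product: 3 4-(benzyloxy)-2,6-dimethoxyphenol
Conditions: BnBr (1.0 equiv), K2CO3 (1.0 equiv), DMF, 0 °C to rt, N2
Reagents that add atoms: benzyl bromide, BrCc1ccccc1
Why: In this Williamson ether synthesis with one equivalent of weak base, the C4 hydroxyl is the more acidic (meta to both methoxy groups) and is unhindered, whereas the C1 hydroxyl is flanked and hydrogen-bonded by two methoxy groups, so monoalkylation should fall on O4.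

Step 3
Reactants: 3 4-(benzyloxy)-2,6-dimethoxyphenol (2.2 equiv); 4 2,6-difluoro-4-methoxybenzaldehyde
Product: 6 2,6-bis[4-(benzyloxy)-2,6-dimethoxyphenoxy]-4-methoxybenzaldehyde, via mono-ether fluoroaldehyde 5 (not isolated)
Conditions: K2CO3 (3 equiv), DMF, 110 °C, N2
Reagents that add atoms: none
Why: In this two-fold nucleophilic aromatic substitution (addition–elimination), both C–F carbons lie ortho to the formyl acceptor and meta to the oxygen donors, so the first aryloxy group does not switch off the second substitution, and the benzyl ethers and the non-enolisable aldehyde tolerate carbonate in hot DMF.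

Step 4
Reactants: 6 2,6-bis[4-(benzyloxy)-2,6-dimethoxyphenoxy]-4-methoxybenzaldehyde
Product: 7 2,6-bis(4-hydroxy-2,6-dimethoxyphenoxy)-4-methoxybenzaldehyde
Conditions: H2 (1 atm), 10% Pd/C, EtOAc, rt, stopped after two equivalents of H2
Reagents that add atoms: none
Why: In this catalytic hydrogenolysis of aryl benzyl ethers, run in neutral ethyl acetate at one atmosphere, the O–benzyl bonds should be cleaved faster than the doubly ortho-substituted, donor-conjugated formyl group is reduced.

Step 5
Reactants: 7 2,6-bis(4-hydroxy-2,6-dimethoxyphenoxy)-4-methoxybenzaldehyde; 8 1,3,5-trimethoxybenzene (6 equiv)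
Product: 10 2,6-bis[4-hydroxy-2,6-dimethoxy-3-(2,4,6-trimethoxyphenyl)phenoxy]-4-methoxybenzaldehyde, via mono-arylated triad 9 (not isolated)
Conditions: boron-doped diamond anode, Ni cathode, undivided cell, [Et3NMe][O3SOMe] (0.09 M), HFIP/MeOH 82:18, 50 °C, 2.8 mA cm−2, 4.4 F per mol of 7
Reagents that add atoms: none
Why: The two free phenols (E4–OH, F4–OH) are the most easily oxidised sites of 7, so the anode removes one electron and one proton from one of them and leaves a phenoxyl radical held in a hydrogen-bonded shell of hexafluoroisopropanol; one of the three equivalent C–H carbons of 8 adds to its ortho carbon E5, a second electron transfer with loss of two protons re-aromatises both rings, and the same sequence on ring F carries 9 on to 10. The closest known reaction type is the anodic dehydrogenative phenol–arene cross-coupling in fluorinated alcohols, which joins the ortho carbon of alkoxyphenols to methoxyarenes without halide or boron on either partner, an asset here because both new bonds are tetra-ortho-substituted. No ring is closed and no stereocentre or stereogenic axis is created, because rings H and I each carry two identical ortho methoxy groups. Site selectivity is fixed by the substrate: the para carbons E1 and F1 bear the ether oxygen to ring D, and E3/E5 (F3/F5) are equivalent by the local symmetry of each ring, so the first arylation of each ring can give only one product. Chemoselectivity rests on the D1 formyl group, which makes ring D too electron-poor to be oxidised or to act as the nucleophile, on the excess of 8, which outruns phenol–phenol coupling, and on metering the charge, since the twisted and more crowded biaryl phenol should be harder to oxidise and to approach than the starting phenol, which holds back a second arylation at E3 or F3.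

Step 6
Reactants: 10 2,6-bis[4-hydroxy-2,6-dimethoxy-3-(2,4,6-trimethoxyphenyl)phenoxy]-4-methoxybenzaldehyde
Product: 11 4-methoxy-2,6-bis[2,4,6-trimethoxy-3-(2,4,6-trimethoxyphenyl)phenoxy]benzaldehyde
Conditions: MeI (4 equiv), K2CO3 (4 equiv), DMF, 40 °C
Reagents that add atoms: iodomethane, CI
Why: Williamson O-methylation caps E4–OH and F4–OH, so that the hydroxyl set free in the next step is the only one in this fragment, and the small electrophile copes with the neighbouring aryl groups.

Step 7
Reactants: 11 4-methoxy-2,6-bis[2,4,6-trimethoxy-3-(2,4,6-trimethoxyphenyl)phenoxy]benzaldehyde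
Product: 13 4-methoxy-2,6-bis[2,4,6-trimethoxy-3-(2,4,6-trimethoxyphenyl)phenoxy]phenol, via aryl formate 12 (not isolated)
Conditions: mCPBA (1.5 equiv), CH2Cl2, 0 °C to rt; aqueous Na2S2O3/NaHCO3 wash; crude 12, K2CO3 (cat.), MeOH, rt
Reagents that add atoms: mCPBA, OOC(=O)c1cccc(Cl)c1
Why: This is a Baeyer–Villiger oxidation of an electron-rich benzaldehyde, the peracid counterpart of the Dakin reaction, which is chosen because ring D has no free ortho or para hydroxyl for the alkaline peroxide version; the 2,4,6-trioxygenated aryl group migrates from the Criegee adduct in preference to hydride, and formate 12 is cleaved by mild methanolysis.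

Step 8
Reactants: 3 4-(benzyloxy)-2,6-dimethoxyphenol; 14 1-bromo-3,5-dimethoxybenzene
Product: 15 5-(benzyloxy)-2-(3,5-dimethoxyphenoxy)-1,3-dimethoxybenzene
Conditions: CuI (10 mol %), picolinic acid (20 mol %), K3PO4 (2 equiv), DMSO, 90 °C, Ar
Reagents that add atoms: none
Why: In this ligand-accelerated Ullmann diaryl ether synthesis, the CuI/picolinic acid system accepts 2,6-disubstituted phenols and the bromide has no ortho substituent, so only a di-ortho-substituted ether has to form.

Step 9
Reactants: 15 5-(benzyloxy)-2-(3,5-dimethoxyphenoxy)-1,3-dimethoxybenzene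
Product: 16 4-(3,5-dimethoxyphenoxy)-3,5-dimethoxyphenol
Conditions: H2 (1 atm), 10% Pd/C, EtOAc/EtOH, rt
Reagents that add atoms: none
Why: Catalytic hydrogenolysis removes the benzyl group, while diaryl ether and aryl methyl ether bonds are inert under these conditions.

Step 10
Reactants: 16 4-(3,5-dimethoxyphenoxy)-3,5-dimethoxyphenol; 8 1,3,5-trimethoxybenzene (3 equiv)
Product: 17 4-(3,5-dimethoxyphenoxy)-3,5-dimethoxy-2-(2,4,6-trimethoxyphenyl)phenol
Conditions: boron-doped diamond anode, Ni cathode, undivided cell, [Et3NMe][O3SOMe] (0.09 M), HFIP/MeOH 82:18, 50 °C, 2.8 mA cm−2, 2.2 F per mol of 16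
Reagents that add atoms: none
Why: This is the same anodic dehydrogenative phenol–arene cross-coupling as in step 5, now at B4–OH, where the para carbon B1 is blocked, B3 and B5 are equivalent, and ring A (aryloxy in place of one methoxy group, and outnumbered by 8) should be the poorer nucleophile.

Step 11
Reactants: 18 4-bromo-1-fluoro-2-methoxybenzene
Product: 20 5-bromo-2-fluoro-3-methoxybenzaldehyde, via aryllithium 19 (not isolated)
Conditions: LDA (1.1 equiv), THF, −78 °C; DMF (1.5 equiv), −78 °C; 1 M HCl
Reagents that add atoms: N,N-dimethylformamide, CN(C)C=O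
Why: In this directed ortho-lithiation and formylation, the amide base removes the proton next to fluorine, the most acidifying substituent, rather than the proton wedged between OMe and Br; it causes no bromine–lithium exchange, and at −78 °C 19 is trapped by DMF before it can lose LiF.

Step 12
Reactants: 17 4-(3,5-dimethoxyphenoxy)-3,5-dimethoxy-2-(2,4,6-trimethoxyphenyl)phenol; 20 5-bromo-2-fluoro-3-methoxybenzaldehyde
Product: 21 5-bromo-2-[4-(3,5-dimethoxyphenoxy)-3,5-dimethoxy-2-(2,4,6-trimethoxyphenyl)phenoxy]-3-methoxybenzaldehyde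
Conditions: Cs2CO3 (2 equiv), DMF, 100 °C, N2
Reagents that add atoms: none
Why: In this nucleophilic aromatic substitution, the fluoride is ortho to the formyl group and para to bromine, addition to a C–F carbon is far less sensitive to crowding than a metal-mediated coupling, which suits this tri-ortho-substituted ether, and the bromide (meta to the formyl group) is not activated.

Step 13
Reactants: 21 5-bromo-2-[4-(3,5-dimethoxyphenoxy)-3,5-dimethoxy-2-(2,4,6-trimethoxyphenyl)phenoxy]-3-methoxybenzaldehyde
Product: 23 5-bromo-2-[4-(3,5-dimethoxyphenoxy)-3,5-dimethoxy-2-(2,4,6-trimethoxyphenyl)phenoxy]-3-methoxyphenol, via aryl formate 22 (not isolated)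
Conditions: mCPBA (1.5 equiv), CH2Cl2, rt; aqueous Na2S2O3/NaHCO3 wash; crude 22, K2CO3 (cat.), MeOH, rt
Reagents that add atoms: mCPBA, OOC(=O)c1cccc(Cl)c1
Why: In this Baeyer–Villiger oxidation and formate methanolysis, the ortho aryloxy donor favours aryl migration, as in 5-bromo-2-alkoxybenzaldehydes, and the C–Br bond is untouched.

Step 14
Reactants: 23 5-bromo-2-[4-(3,5-dimethoxyphenoxy)-3,5-dimethoxy-2-(2,4,6-trimethoxyphenyl)phenoxy]-3-methoxyphenol
Product: 24 5-bromo-2-[4-(3,5-dimethoxyphenoxy)-3,5-dimethoxy-2-(2,4,6-trimethoxyphenyl)phenoxy]-1,3-dimethoxybenzene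
Conditions: MeI (2 equiv), K2CO3 (2 equiv), DMF, rt
Reagents that add atoms: iodomethane, CI
Why: Williamson O-methylation of the single free phenol completes ring C as a 2,6-dimethoxy-4-bromophenyl ether.

Step 15
Reactants: 13 4-methoxy-2,6-bis[2,4,6-trimethoxy-3-(2,4,6-trimethoxyphenyl)phenoxy]phenol; 24 5-bromo-2-[4-(3,5-dimethoxyphenoxy)-3,5-dimethoxy-2-(2,4,6-trimethoxyphenyl)phenoxy]-1,3-dimethoxybenzene
Product: 25 docosa-O-methyl ether of the target (all 22 hydroxyl groups as OMe)
Conditions: CuI (30 mol %), picolinic acid (60 mol %), K3PO4 (2.5 equiv), DMSO, 110 °C, Ar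
Reagents that add atoms: none
Why: In this ligand-accelerated Ullmann diaryl ether synthesis, all the crowding sits on the phenol side, which this catalyst system tolerates, while C4–Br has hydrogen at both ortho positions, and neither partner carries another free hydroxyl or halide.

Step 16
Reactants: 25 docosa-O-methyl ether of the target
Product: 26 CNP0117322.0
Conditions: BBr3 (about 2 equiv per OMe), CH2Cl2, −78 °C to rt, Ar; ice-water
Reagents that add atoms: none
Why: In this Lewis acid cleavage of aryl methyl ethers, bromide attacks the methyl carbon of each boron-complexed ether, whereas the diaryl ether and biaryl bonds offer no sp3 carbon and should survive, and hydrolysis of the boron aryloxides frees the 22 phenols.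

## Compound list

1 | 2,6-dimethoxy-1,4-benzoquinone | COC1=CC(=O)C=C(OC)C1=O | starting material
2 | 2,6-dimethoxybenzene-1,4-diol | COc1cc(O)cc(OC)c1O | intermediate
3 | 4-(benzyloxy)-2,6-dimethoxyphenol | COc1cc(OCc2ccccc2)cc(OC)c1O | intermediate
4 | 2,6-difluoro-4-methoxybenzaldehyde | COc1cc(F)c(C=O)c(F)c1 | starting material
5 | 2-[4-(benzyloxy)-2,6-dimethoxyphenoxy]-6-fluoro-4-methoxybenzaldehyde | COc1cc(F)c(C=O)c(Oc2c(OC)cc(OCc3ccccc3)cc2OC)c1 | intermediate (not isolated)
6 | 2,6-bis[4-(benzyloxy)-2,6-dimethoxyphenoxy]-4-methoxybenzaldehyde | COc1cc(Oc2c(OC)cc(OCc3ccccc3)cc2OC)c(C=O)c(Oc2c(OC)cc(OCc3ccccc3)cc2OC)c1 | intermediate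
7 | 2,6-bis(4-hydroxy-2,6-dimethoxyphenoxy)-4-methoxybenzaldehyde | COc1cc(Oc2c(OC)cc(O)cc2OC)c(C=O)c(Oc2c(OC)cc(O)cc2OC)c1 | intermediate
8 | 1,3,5-trimethoxybenzene | COc1cc(OC)cc(OC)c1 | starting material
9 | 2-(4-hydroxy-2,6-dimethoxyphenoxy)-6-[4-hydroxy-2,6-dimethoxy-3-(2,4,6-trimethoxyphenyl)phenoxy]-4-methoxybenzaldehyde | COc1cc(Oc2c(OC)cc(O)cc2OC)c(C=O)c(Oc2c(OC)cc(O)c(-c3c(OC)cc(OC)cc3OC)c2OC)c1 | intermediate (not isolated)
10 | 2,6-bis[4-hydroxy-2,6-dimethoxy-3-(2,4,6-trimethoxyphenyl)phenoxy]-4-methoxybenzaldehyde | COc1cc(Oc2c(OC)cc(O)c(-c3c(OC)cc(OC)cc3OC)c2OC)c(C=O)c(Oc2c(OC)cc(O)c(-c3c(OC)cc(OC)cc3OC)c2OC)c1 | intermediate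
11 | 4-methoxy-2,6-bis[2,4,6-trimethoxy-3-(2,4,6-trimethoxyphenyl)phenoxy]benzaldehyde | COc1cc(Oc2c(OC)cc(OC)c(-c3c(OC)cc(OC)cc3OC)c2OC)c(C=O)c(Oc2c(OC)cc(OC)c(-c3c(OC)cc(OC)cc3OC)c2OC)c1 | intermediate
12 | 4-methoxy-2,6-bis[2,4,6-trimethoxy-3-(2,4,6-trimethoxyphenyl)phenoxy]phenyl formate | COc1cc(Oc2c(OC)cc(OC)c(-c3c(OC)cc(OC)cc3OC)c2OC)c(OC=O)c(Oc2c(OC)cc(OC)c(-c3c(OC)cc(OC)cc3OC)c2OC)c1 | intermediate (not isolated)
13 | 4-methoxy-2,6-bis[2,4,6-trimethoxy-3-(2,4,6-trimethoxyphenyl)phenoxy]phenol | COc1cc(Oc2c(OC)cc(OC)c(-c3c(OC)cc(OC)cc3OC)c2OC)c(O)c(Oc2c(OC)cc(OC)c(-c3c(OC)cc(OC)cc3OC)c2OC)c1 | intermediate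
14 | 1-bromo-3,5-dimethoxybenzene | COc1cc(Br)cc(OC)c1 | starting material
15 | 5-(benzyloxy)-2-(3,5-dimethoxyphenoxy)-1,3-dimethoxybenzene | COc1cc(OC)cc(Oc2c(OC)cc(OCc3ccccc3)cc2OC)c1 | intermediate
16 | 4-(3,5-dimethoxyphenoxy)-3,5-dimethoxyphenol | COc1cc(OC)cc(Oc2c(OC)cc(O)cc2OC)c1 | intermediate
17 | 4-(3,5-dimethoxyphenoxy)-3,5-dimethoxy-2-(2,4,6-trimethoxyphenyl)phenol | COc1cc(OC)cc(Oc2c(OC)cc(O)c(-c3c(OC)cc(OC)cc3OC)c2OC)c1 | intermediate
18 | 4-bromo-1-fluoro-2-methoxybenzene | COc1cc(Br)ccc1F | starting material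
19 | (5-bromo-2-fluoro-3-methoxyphenyl)lithium | COc1cc(Br)cc([Li])c1F | intermediate (not isolated)
20 | 5-bromo-2-fluoro-3-methoxybenzaldehyde | COc1cc(Br)cc(C=O)c1F | intermediate
21 | 5-bromo-2-[4-(3,5-dimethoxyphenoxy)-3,5-dimethoxy-2-(2,4,6-trimethoxyphenyl)phenoxy]-3-methoxybenzaldehyde | COc1cc(OC)cc(Oc2c(OC)cc(Oc3c(OC)cc(Br)cc3C=O)c(-c3c(OC)cc(OC)cc3OC)c2OC)c1 | intermediate
22 | 5-bromo-2-[4-(3,5-dimethoxyphenoxy)-3,5-dimethoxy-2-(2,4,6-trimethoxyphenyl)phenoxy]-3-methoxyphenyl formate | COc1cc(OC)cc(Oc2c(OC)cc(Oc3c(OC)cc(Br)cc3OC=O)c(-c3c(OC)cc(OC)cc3OC)c2OC)c1 | intermediate (not isolated)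
23 | 5-bromo-2-[4-(3,5-dimethoxyphenoxy)-3,5-dimethoxy-2-(2,4,6-trimethoxyphenyl)phenoxy]-3-methoxyphenol | COc1cc(OC)cc(Oc2c(OC)cc(Oc3c(OC)cc(Br)cc3O)c(-c3c(OC)cc(OC)cc3OC)c2OC)c1 | intermediate
24 | 5-bromo-2-[4-(3,5-dimethoxyphenoxy)-3,5-dimethoxy-2-(2,4,6-trimethoxyphenyl)phenoxy]-1,3-dimethoxybenzene | COc1cc(OC)cc(Oc2c(OC)cc(Oc3c(OC)cc(Br)cc3OC)c(-c3c(OC)cc(OC)cc3OC)c2OC)c1 | intermediate
25 | docosa-O-methyl ether of the target | COc1cc(OC)cc(Oc2c(OC)cc(Oc3c(OC)cc(Oc4c(Oc5c(OC)cc(OC)c(-c6c(OC)cc(OC)cc6OC)c5OC)cc(OC)cc4Oc4c(OC)cc(OC)c(-c5c(OC)cc(OC)cc5OC)c4OC)cc3OC)c(-c3c(OC)cc(OC)cc3OC)c2OC)c1 | intermediate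
26 | CNP0117322.0 | Oc1cc(O)cc(Oc2c(O)cc(Oc3c(O)cc(Oc4c(Oc5c(O)cc(O)c(-c6c(O)cc(O)cc6O)c5O)cc(O)cc4Oc4c(O)cc(O)c(-c5c(O)cc(O)cc5O)c4O)cc3O)c(-c3c(O)cc(O)cc3O)c2O)c1 | target

## Step count and risks

Total step count: 16.
Longest linear sequence: 10 steps (1, 2, 8, 9, 10, 12, 13, 14, 15, 16). The branch through the key step has 9 steps (1–7, 15, 16), and step 11 is a one-step side branch.

**Step 5.**
- What may go wrong: the coupling may stall after the first arylation because of the crowding at a tetra-ortho-substituted axis. It may also run on to a second arylation at the remaining ortho carbon, to phenol–phenol coupling, or to over-oxidation of the phenol rings.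
- Fallback: it sets out from 7 and comes back at 11, replacing C–H/C–H coupling by halogenation and cross-coupling. 7 is brominated once on each phenol ring (NBS, 2 equiv, CH2Cl2, −40 °C), the hydroxyl directing to its ortho carbon and the formyl group protecting ring D. This gives 2,6-bis(3-bromo-4-hydroxy-2,6-dimethoxyphenoxy)-4-methoxybenzaldehyde F1.
- O-methylation (MeI, K2CO3, DMF) gives 2,6-bis(3-bromo-2,4,6-trimethoxyphenoxy)-4-methoxybenzaldehyde F2.
- A double Suzuki–Miyaura coupling with 2,4,6-trimethoxyphenylboronic acid (Pd(OAc)2, SPhos, K3PO4, toluene/H2O, 100 °C), a ligand system made for tetra-ortho-substituted biaryls, should then give 11.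

**Step 15.**
- What may go wrong: crowding around the D1 phenoxide and the electron-rich character of the bromide may slow C–O bond formation so far that reductive loss of bromine and catalyst decay take over.
- Fallback: it sets out from 24 and comes back at 25, changing from a halide coupling at 110 °C to an oxidative boron coupling at room temperature. Miyaura borylation (B2pin2, Pd(dppf)Cl2, KOAc, dioxane, 90 °C) gives the C4 pinacol boronate of the A–B–G–C fragment F3.
- Periodate cleavage of the pinacol ester (NaIO4, NH4OAc, acetone/H2O, rt) gives the C4 boronic acid of the A–B–G–C fragment F4.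
- Chan–Lam coupling of F4 with 13 (Cu(OAc)2, pyridine, 4 Å MS, CH2Cl2, air, rt), a reaction type known to accept 2,6-disubstituted phenols, should give 25.

**Step 16.**
- What may go wrong: the twenty-two ether cleavages may stall when partly cleaved boron aryloxides precipitate. The free polyphenol may also be lost through air oxidation on chromatographic supports, or through acid-induced cyclodehydration of the 2,2'-dihydroxybiaryl units on warming.
- Fallback: it sets out from 25 and comes back at 26, replacing direct isolation by derivatisation, purification and release. The crude product of the BBr3 treatment is peracetylated (Ac2O, pyridine, rt) to the docosaacetate of the target F5.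
- F5 is stable to air and can be separated on silica gel from under-cleaved, methoxy-bearing congeners, which are returned to BBr3.
- Zemplén transesterification of F5 (NaOMe cat., MeOH, Ar, then acidic ion-exchange resin) should release 26.

Further compounds
F1 | step 5 | 2,6-bis(3-bromo-4-hydroxy-2,6-dimethoxyphenoxy)-4-methoxybenzaldehyde | COc1cc(Oc2c(OC)cc(O)c(Br)c2OC)c(C=O)c(Oc2c(OC)cc(O)c(Br)c2OC)c1
F2 | step 5 | 2,6-bis(3-bromo-2,4,6-trimethoxyphenoxy)-4-methoxybenzaldehyde | COc1cc(Oc2c(OC)cc(OC)c(Br)c2OC)c(C=O)c(Oc2c(OC)cc(OC)c(Br)c2OC)c1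
F3 | step 15 | C4 pinacol boronate of the A–B–G–C fragment | COc1cc(OC)cc(Oc2c(OC)cc(Oc3c(OC)cc(B4OC(C)(C)C(C)(C)O4)cc3OC)c(-c3c(OC)cc(OC)cc3OC)c2OC)c1
F4 | step 15 | C4 boronic acid of the A–B–G–C fragment | COc1cc(OC)cc(Oc2c(OC)cc(Oc3c(OC)cc(B(O)O)cc3OC)c(-c3c(OC)cc(OC)cc3OC)c2OC)c1
F5 | step 16 | docosaacetate of the target | CC(=O)Oc1cc(OC(C)=O)cc(Oc2c(OC(C)=O)cc(Oc3c(OC(C)=O)cc(Oc4c(Oc5c(OC(C)=O)cc(OC(C)=O)c(-c6c(OC(C)=O)cc(OC(C)=O)cc6OC(C)=O)c5OC(C)=O)cc(OC(C)=O)cc4Oc4c(OC(C)=O)cc(OC(C)=O)c(-c5c(OC(C)=O)cc(OC(C)=O)cc5OC(C)=O)c4OC(C)=O)cc3OC(C)=O)c(-c3c(OC(C)=O)cc(OC(C)=O)cc3OC(C)=O)c2OC(C)=O)c1
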